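A run time means little until it is held against the time a flask needs to clear its substrate, so two times matter here: the run time t and the clearing time τ.

| flask | substrate | reagent in the second phase | remark | time | volume of the second phase over the first |
|---|---|---|---|---|---|
| Tuesday's | 30 mM | 1.1 equiv | run made earlier |  |  |
| larch | 27 mM | 1.10 equiv |  | 6.0 h | 1.0 |
| alder | 27 mM | 0.740 equiv |  | 6.0 h | 1.0 |
| oak | 40 mM | 0.550 equiv |  | 6.0 h | 1.0 |
| ash | 50 mM | 4.40 equiv |  | 6.0 h | 1.0 |

- Tuesday's (time / min: target / %, substrate / %): 8.00: 1.7, 84.4; 25.0: 12.0, 66.7; 40.0: 20.7, 56.1; 60.0: 30.3, 53.9; 90.0: 39.6, 43.2; 120: 48.7, 37.1

(readings scatter by 1 percentage point)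

- charges count per volume of the first phase; a concentration in a rate is the amount of a species over the volume of its own phase; every rate counts per litre of the first phase
- the analysis behind the earlier runs scatters by 1 percentage point, standard deviation
- the earlier runs hold the two phases in the same ratio of volumes as the flask asked about
- a reading or a percentage of target counts all its forms, free or not

* the flasks put in order of amount of target, in percent of the substrate charged, best first, at 6.0 h (larch / alder / oak / ash)
* the amount of target, in percent of the substrate charged of the flask you put first, at 6.0 h
* the amount of target, in percent of the substrate charged of the flask you put last, at 6.0 h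

Tuesday's run gives τ as a reading. Over 95.0 min target gains 37 percentage points while substrate averages 51.9%, so the clearing time there, substrate present over its rate of turning into target, reads 134 min, with about 23.9 mM of reagent unspent on average, on a one-to-one count. Taking substrate loss as pseudo-first-order, with τ inverse to the unspent reagent, ash on its full charge gets 14.6 min as its clearing time τ. Hence t/τ is 24.7 for ash, and ash should clear its substrate well inside the run. Larch on its full charge has a lower ratio, 3.33, and its 1.10 equiv of reagent is spent as it reacts, so larch should stop short of clearing its substrate. Alder and oak hold 0.740 equiv and 0.550 equiv, less than one equivalent, which makes reagent the limiting reagent on a one-to-one count and puts them lower, oak last with the smallest charge.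

The forecast gives ash > larch > alder > oak, with top 98% (85% to 100%) and low 53% (40% to 55%), and calls ash “large reagent excess, essentially complete”.

The flasks give ash > larch > alder > oak: ash 91.7%, larch 74.6%, alder 55.3%, oak 44.9%.

    target → decomposed product (k = 0.0190 h⁻¹)
    substrate + reagent in the reaction phase → target (k = 390 M⁻¹ h⁻¹)
    substrate ⇌ dormant form (K = 0.360, k = 1.20 h⁻¹)
    target ⇌ product in the second phase, rate k4*([target] - [product in the second phase]/K4) per volume of the first phase (partition coefficient = 8.00, kL = 0.0720 h⁻¹)
    reagent in the reaction phase ⇌ reagent in the second phase, rate k5*([reagent in the reaction phase] - [reagent in the second phase]/K5) per volume of the first phase (partition coefficient = 8.60, kL = 5.10 h⁻¹)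

At 0.380 h ash makes reaction-phase target 24.9 times faster than it uses it up, going into its other forms counted as use. By 6.00 h ash's substrate stands at 0%, and reaction-phase target, whose half-life against decomposition of 36 h is long against the run of 6.0 h, has still yielded 8.27% of decomposed product. The neighbour with ash's equivalents at 12 mM of substrate has, on its full charge, a reckoned τ of 60.8 min, so t/τ is 5.92 and 0.268% of substrate should remain. That neighbour holds 0.13% of its charged substrate unbound at 6.00 h, with target at 92.3%.

Readings and results are calculated with constants of no real substance, noise included.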